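(Readings and results were generated by integration with made-up constants; the scatter is artificial.)

- Sunday's run and Monday's run both charge 2 equiv of Z, with L the limiting reagent, and we ask whether one number can carry their L curves to gamma and beta.

| flask | L | Z | remark | time |
|---|---|---|---|---|
| Sunday's | 7.4 mM | 2 equiv | run made earlier |  |
| Monday's | 5.5 mM | 2 equiv | run made earlier |  |
| gamma | 11 mM | 2.00 equiv |  | 10 d |
| beta | 11 mM | 3.00 equiv |  | 10 d |

- Sunday's (time / d: L / %, E / %): 0.625: 88.0, 11.1; 1.25: 77.7, 19.9; 2.00: 67.4, 27.7; 3.00: 56.1, 33.8; 4.00: 48.2, 39.1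
- Monday's (time / d: L / %, E / %): 0.625: 90.7, 8.3; 1.25: 82.4, 15.8; 2.00: 74.1, 22.6; 3.00: 63.8, 28.6; 4.00: 57.1, 34.1

(scatter of a reading: 0.3 percentage points)

- percent here means L units held: one J counts as two
- what is said of E includes G
- G is a solid; its amount is given per volume of the solution
- on the list of suspects stand: L + Z <-> Q + E; Z + Q <-> X; L + E -> J; G <-> E

1. part of the L that has reacted at the end, gamma
2. part of the L that has reacted at the end, beta
3. what raising the equivalents of Z from its lowest to its highest value here does to the part of the L that has reacted (changes below 5 percentage points count as none) (no change / it falls / it rises)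

- For the single step L + Z, we take D = k([Z] − [L])t, with both concentrations as charged: the spare Z times the rate constant times the time.
- Early on, L falls with k[Z]. Late, it is pseudo-first-order in the spare Z and falls as exp(−D). Joining both ends, the part of L left at M equivalents is (M − 1)/(M·exp(D) − 1).
- Sunday's last reading inverts to 0.430, and Monday's to 0.319.
- To test one number, we scale Sunday's D to Monday's [L]. This predicts 57.0% of L left against the reading of 57.1%, with a scatter of 0.3 percentage points.
- The test has a limit: L and E together already fall 13 points short at Sunday's last reading.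
- Scaled by [L] and time, gamma's spare-Z number, D, is 1.60, and beta's is 3.20; both lie above the 0.430 read from Sunday's last reading. Our reckoning gives 88.7% and 97.2% reacted, a rise of 8.5 points.
- The forecast says 78% (71% to 88%) and 84% (77% to 94%), and on the trend, it rises. It holds that “the back reaction Q + E matters”. Our figures stand above both ranges.

    L + Z ⇌ Q + E (K = 15.0, k = 1.70 × 10⁻⁴ L mol⁻¹ s⁻¹)
    Z + Q ⇌ X, settled at all times (K = 43000 L mol⁻¹)
    L + E → J (k = 1.70 × 10⁻⁴ L mol⁻¹ s⁻¹)
    G ⇌ E, rate k4*(cs4 - [E]) while solid is left; crystals form when [E] > cs4 (solubility = 3.60 mM, k = 3.30 × 10⁻⁵ s⁻¹)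

- Gamma gives 87.0% and beta 96.1%, and the answer on the trend is: it rises, by 9.1 points, while our figures stood 1.7 points and 1.1 points higher. Taking out the way back, Q + E to L + Z, makes no difference to gamma or beta. With 3.40 equiv of Z and all else as in gamma, 1.60 scaled by the spare Z gives a D of 3.84 and 98.5% reacted; that flask gives 97.7%.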